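## Retrosynthetic overview

1. The target ⇐ its hexamethyl ether (global O-demethylation) ⇐ secondary benzylic alcohol (oxidation) ⇐ exocyclic alkene on C1 (hydroboration from the face opposite the two cis aryl groups sets C1).
2. Key disconnection: the C2–C3 bond of the five-membered ring, closed by intramolecular C–H insertion of a diaryl carbene at C3 (from a benzophenone hydrazone) into the C2–H bond. This is the only ring-forming step; all four benzene rings are bought.
3. Enabling feature: C1 carries two one-carbon arms, C2 and the exocyclic carbonyl carbon, each bonded to a 4-oxygenated phenyl ring, so the C1 unit comes from one ester and two equivalents of one benzyl Grignard reagent. C3 is a methine between ring A and the 3,5-dioxygenated ring (a diaryl carbene carbon) and lies 1,5 to the hydridic, benzylic and allylic C2–H; the cis C2/C3 relation is the usual outcome of such insertions.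
4. Carbene precursor ⇐ aryl bromide + 3,5-dimethoxybenzonitrile (aryllithium addition, then transimination with hydrazine); aryl bromide ⇐ dehydration of the symmetric carbinol ⇐ methyl 2-bromo-3,5-dimethoxybenzoate + 4-methoxybenzylmagnesium chloride.

Key step: step 6

Remark on labels: C1, C2 and C3 are the sp3 carbons of the five-membered ring carrying the 4-hydroxybenzoyl, 4-hydroxyphenyl and 3,5-dihydroxyphenyl groups; C3a and C7a are the ring-fusion carbons next to C3 and C1; ring A is the fused benzene ring (oxygen at C4 and C6).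

Assumption: the target's descriptors place all three substituents at C1, C2 and C3 on one face, (1R,2R,3R); the (R)-configured catalyst of step 6 is taken to give the (2S,3R) indane, and the mirror-image complex Rh2(S-PTAD)4 would be used if the sense of induction on this substrate were the opposite.

Remark: the trisubstituted alkene of step 3 is carried as its E isomer; any Z isomer separated there would be returned to the equilibrating acid of step 3.

## Route

Step 1
Reactants: 1 methyl 3,5-dimethoxybenzoate
Product: 2 methyl 2-bromo-3,5-dimethoxybenzoate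
Conditions: NBS (1.05 equiv), MeCN, 0 °C → rt
Reagents that add atoms: N-bromosuccinimide, O=C1CCC(=O)N1Br
Why: Electrophilic aromatic bromination should go at C2, which is para to one methoxy group and ortho to the other, rather than at the position flanked by both methoxy groups.

Step 2
Reactants: 2 methyl 2-bromo-3,5-dimethoxybenzoate; 3 4-methoxybenzylmagnesium chloride (two equivalents are incorporated)
Product: 5 2-(2-bromo-3,5-dimethoxyphenyl)-1,3-bis(4-methoxyphenyl)propan-2-ol, via ketone 4 (not isolated)
Conditions: 3 (2.6 equiv), THF, 0 °C → rt; aq. NH4Cl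
Reagents that add atoms: none
Why: Double Grignard addition to the ester, through the more electrophilic ketone 4, should give the symmetric tertiary carbinol, the weakly basic benzyl Grignard reagent adding faster than it enolises 4 and leaving the aryl bromide untouched.

Step 3
Reactants: 5 2-(2-bromo-3,5-dimethoxyphenyl)-1,3-bis(4-methoxyphenyl)propan-2-ol
Product: 6 2-bromo-1-[(1E)-1,3-bis(4-methoxyphenyl)prop-1-en-2-yl]-3,5-dimethoxybenzene
Conditions: TsOH·H2O (5 mol %), toluene, 80 °C
Reagents that add atoms: none
Why: Acid-catalysed E1 dehydration of the tertiary benzylic alcohol can give only one constitution because the two arms are identical, and equilibration under the acid should favour the E isomer, in which ring A and the anisyl ring are trans across the double bond.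

Step 4
Reactants: 6 2-bromo-1-[(1E)-1,3-bis(4-methoxyphenyl)prop-1-en-2-yl]-3,5-dimethoxybenzene; 7 3,5-dimethoxybenzonitrile
Product: 9 1-{2-[(1E)-1,3-bis(4-methoxyphenyl)prop-1-en-2-yl]-4,6-dimethoxyphenyl}-1-(3,5-dimethoxyphenyl)methanimine, via aryllithium 8 (not isolated)
Conditions: n-BuLi (1.05 equiv), THF, −78 °C; 7, −78 → 0 °C; MeOH
Reagents that add atoms: none
Why: Bromine–lithium exchange followed by addition of the aryllithium to the nitrile should stop at the N-lithio ketimine (no second addition) and give the N–H ketimine on methanol quench, the low temperature letting exchange and addition outrun proton transfer from the allylic CH2 group.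

Step 5
Reactants: 9 1-{2-[(1E)-1,3-bis(4-methoxyphenyl)prop-1-en-2-yl]-4,6-dimethoxyphenyl}-1-(3,5-dimethoxyphenyl)methanimine
Product: 10 {2-[(1E)-1,3-bis(4-methoxyphenyl)prop-1-en-2-yl]-4,6-dimethoxyphenyl}(3,5-dimethoxyphenyl)methanone hydrazone (E/Z mixture at C=N, of no consequence)
Conditions: N2H4 (1 M in THF, 5 equiv), AcOH (10 mol %), EtOH, 60 °C
Reagents that add atoms: hydrazine, NN
Why: Transimination (addition of hydrazine to the protonated ketimine and loss of ammonia) should give the hydrazone of this doubly ortho-substituted benzophenone more readily than condensation with the ketone itself would.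

Step 6
Reactants: 10 {2-[(1E)-1,3-bis(4-methoxyphenyl)prop-1-en-2-yl]-4,6-dimethoxyphenyl}(3,5-dimethoxyphenyl)methanone hydrazone
Product: 12 (2S,3R)-3-(3,5-dimethoxyphenyl)-4,6-dimethoxy-1-[(E)-(4-methoxyphenyl)methylidene]-2-(4-methoxyphenyl)-2,3-dihydro-1H-indene (aryl groups at C2 and C3 cis), via diazoalkane 11 (not isolated)
Conditions: MnO2 (8 equiv), Rh2(R-PTAD)4 (1 mol %), CH2Cl2/MeCN, −20 → 0 °C, slow addition of 10
Reagents that add atoms: none
Why: MnO2 dehydrogenates the hydrazone to diaryldiazomethane 11, which loses N2 on the dirhodium tetracarboxylate to give an electrophilic donor/donor carbene at C3; this takes up hydride from the allylic, anisyl-benzylic C2–H through a six-membered array and the C3–C2 bond closes at once (intramolecular carbene C–H insertion). The closest known reaction type is the Rh2(R-PTAD)4-catalysed 1,5 C–H insertion of diaryl carbenes generated from benzophenone hydrazones with MnO2, which gives cis-2,3-diaryl-2,3-dihydrobenzofurans and 1,2-disubstituted indanes with high enantioselectivity. The five-membered ring is closed in the 1,5-insertion mode, C3 onto C2, with C3a, C7a and the sp2 carbon C1 as the other ring atoms. C3 and C2 are both created here: their cis relation should follow from hydride transfer and C–C bond formation on the same face of the carbene before any rotation, and their absolute configuration from the chiral pocket of the four N-phthaloyl-adamantylglycinate ligands (catalyst control, no stereocentre in the substrate). The step needs site selectivity for C2–H over the C–H bonds of the ortho methoxy group and chemoselectivity over the C1 alkene and over 1,7-electrocyclisation of 11: the C2–H bonds are by far the most hydridic, carbene addition to the alkene would need a four-membered or bicyclo[2.1.0] ring, and the slow addition keeps 11 at a low stationary concentration. Because both arms on C1 end in a 4-methoxyphenyl group, bond formation at either end of the developing 1,3-dianisylallyl unit would give the same skeleton, and the E geometry keeps the anisyl group away from the peri C7–H.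

Step 7
Reactants: 12 (2S,3R)-3-(3,5-dimethoxyphenyl)-4,6-dimethoxy-1-[(E)-(4-methoxyphenyl)methylidene]-2-(4-methoxyphenyl)-2,3-dihydro-1H-indene
Product: 14 (R)-[(1R,2R,3R)-3-(3,5-dimethoxyphenyl)-4,6-dimethoxy-2-(4-methoxyphenyl)-2,3-dihydro-1H-inden-1-yl](4-methoxyphenyl)methanol, via alkylborane 13 (not isolated)
Conditions: BH3·THF (3 equiv), THF, 0 °C → rt; then 3 M NaOH, 30% H2O2, 0 °C → rt
Reagents that add atoms: hydrogen peroxide, OO
Why: Brown hydroboration–oxidation should add H–B syn across the exocyclic alkene with boron on the less substituted benzylic carbon and from the face opposite the two cis aryl groups, so that the new C1–H is trans to them and the carbinol arm cis (all-cis ring, substrate control), the C–B bond then being oxidised with retention and the E alkene geometry fixing the (R) carbinol centre.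

Step 8
Reactants: 14 (R)-[(1R,2R,3R)-3-(3,5-dimethoxyphenyl)-4,6-dimethoxy-2-(4-methoxyphenyl)-2,3-dihydro-1H-inden-1-yl](4-methoxyphenyl)methanol
Product: 15 [(1R,2R,3R)-3-(3,5-dimethoxyphenyl)-4,6-dimethoxy-2-(4-methoxyphenyl)-2,3-dihydro-1H-inden-1-yl](4-methoxyphenyl)methanone (all-cis)
Conditions: Dess–Martin periodinane (1.3 equiv), CH2Cl2, 0 °C → rt
Reagents that add atoms: none
Why: Dess–Martin oxidation of the secondary benzylic alcohol under near-neutral, non-enolising conditions should give the ketone without disturbing the kinetically set C1 centre next to it.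

Step 9
Reactants: 15 [(1R,2R,3R)-3-(3,5-dimethoxyphenyl)-4,6-dimethoxy-2-(4-methoxyphenyl)-2,3-dihydro-1H-inden-1-yl](4-methoxyphenyl)methanone
Product: 16 [(1R,2R,3R)-3-(3,5-dihydroxyphenyl)-4,6-dihydroxy-2-(4-hydroxyphenyl)-2,3-dihydro-1H-inden-1-yl](4-hydroxyphenyl)methanone
Conditions: BBr3 (12 equiv), CH2Cl2, −78 → 20 °C; then H2O, 0 °C
Reagents that add atoms: none
Why: Lewis-acid cleavage of the six aryl methyl ethers (bromide attack on the methyl group of each boron-complexed ether) breaks no bond to a stereocentre, and the low starting temperature should keep the ketone from enolising at C1.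

## Compound list

1 | methyl 3,5-dimethoxybenzoate | COC(=O)c1cc(OC)cc(OC)c1 | starting material
2 | methyl 2-bromo-3,5-dimethoxybenzoate | COC(=O)c1cc(OC)cc(OC)c1Br | intermediate
3 | 4-methoxybenzylmagnesium chloride | COc1ccc(C[Mg]Cl)cc1 | starting material
4 | 1-(2-bromo-3,5-dimethoxyphenyl)-2-(4-methoxyphenyl)ethan-1-one | COc1ccc(CC(=O)c2cc(OC)cc(OC)c2Br)cc1 | intermediate (not isolated)
5 | 2-(2-bromo-3,5-dimethoxyphenyl)-1,3-bis(4-methoxyphenyl)propan-2-ol | COc1ccc(CC(O)(Cc2ccc(OC)cc2)c2cc(OC)cc(OC)c2Br)cc1 | intermediate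
6 | 2-bromo-1-[(1E)-1,3-bis(4-methoxyphenyl)prop-1-en-2-yl]-3,5-dimethoxybenzene | Brc1c(OC)cc(OC)cc1/C(Cc1ccc(OC)cc1)=C/c1ccc(OC)cc1 | intermediate
7 | 3,5-dimethoxybenzonitrile | N#Cc1cc(OC)cc(OC)c1 | starting material
8 | {2-[(1E)-1,3-bis(4-methoxyphenyl)prop-1-en-2-yl]-4,6-dimethoxyphenyl}lithium | [Li]c1c(OC)cc(OC)cc1/C(Cc1ccc(OC)cc1)=C/c1ccc(OC)cc1 | intermediate (not isolated)
9 | 1-{2-[(1E)-1,3-bis(4-methoxyphenyl)prop-1-en-2-yl]-4,6-dimethoxyphenyl}-1-(3,5-dimethoxyphenyl)methanimine | N=C(c1cc(OC)cc(OC)c1)c1c(OC)cc(OC)cc1/C(Cc1ccc(OC)cc1)=C/c1ccc(OC)cc1 | intermediate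
10 | {2-[(1E)-1,3-bis(4-methoxyphenyl)prop-1-en-2-yl]-4,6-dimethoxyphenyl}(3,5-dimethoxyphenyl)methanone hydrazone | NN=C(c1cc(OC)cc(OC)c1)c1c(OC)cc(OC)cc1/C(Cc1ccc(OC)cc1)=C/c1ccc(OC)cc1 | intermediate
11 | 1-[diazo(3,5-dimethoxyphenyl)methyl]-2-[(1E)-1,3-bis(4-methoxyphenyl)prop-1-en-2-yl]-4,6-dimethoxybenzene | [N-]=[N+]=C(c1cc(OC)cc(OC)c1)c1c(OC)cc(OC)cc1/C(Cc1ccc(OC)cc1)=C/c1ccc(OC)cc1 | intermediate (not isolated)
12 | (2S,3R)-3-(3,5-dimethoxyphenyl)-4,6-dimethoxy-1-[(E)-(4-methoxyphenyl)methylidene]-2-(4-methoxyphenyl)-2,3-dihydro-1H-indene | COc1ccc(cc1)/C=C1/c2cc(OC)cc(OC)c2[C@@H](c2cc(OC)cc(OC)c2)[C@H]1c1ccc(OC)cc1 | intermediate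
13 | monoalkylborane carrying BH2 in place of the hydroxyl group of 14, same spatial arrangement | B[C@@H](c1ccc(OC)cc1)[C@H]1c2cc(OC)cc(OC)c2[C@@H](c2cc(OC)cc(OC)c2)[C@H]1c1ccc(OC)cc1 | intermediate (not isolated)
14 | (R)-[(1R,2R,3R)-3-(3,5-dimethoxyphenyl)-4,6-dimethoxy-2-(4-methoxyphenyl)-2,3-dihydro-1H-inden-1-yl](4-methoxyphenyl)methanol | O[C@@H](c1ccc(OC)cc1)[C@H]1c2cc(OC)cc(OC)c2[C@@H](c2cc(OC)cc(OC)c2)[C@H]1c1ccc(OC)cc1 | intermediate
15 | [(1R,2R,3R)-3-(3,5-dimethoxyphenyl)-4,6-dimethoxy-2-(4-methoxyphenyl)-2,3-dihydro-1H-inden-1-yl](4-methoxyphenyl)methanone | O=C(c1ccc(OC)cc1)[C@H]1c2cc(OC)cc(OC)c2[C@@H](c2cc(OC)cc(OC)c2)[C@H]1c1ccc(OC)cc1 | intermediate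
16 | [(1R,2R,3R)-3-(3,5-dihydroxyphenyl)-4,6-dihydroxy-2-(4-hydroxyphenyl)-2,3-dihydro-1H-inden-1-yl](4-hydroxyphenyl)methanone | O=C(c1ccc(O)cc1)[C@H]1c2cc(O)cc(O)c2[C@@H](c2cc(O)cc(O)c2)[C@H]1c1ccc(O)cc1 | target

## Step count and risks

Total step count: 9. Longest linear sequence: 9 steps (1 → 16).

**Step 6 (key step).** The hydride-transfer stage of the insertion creates a 1,3-dianisylallyl cation next to the rhodium-bound C3; if this pair lives long enough to rotate before the C–C bond closes, the cis relation of the C2 and C3 aryl groups is partly lost. The fallback sets out from 10 and comes back at 15; it keeps the insertion for C3 only and resets C2 and C1 afterwards. Step 6 would be run as written and the indane fraction taken on as a mixture of 12 and its C2 epimer, the (2R,3R) trans indane F1. Steps 7 and 8 on this mixture would give 15 together with the 2,3-trans alcohol F2 and the 2,3-trans ketone F3, whose configuration at C1 is of no consequence. Dehydrogenation of the ketone mixture with IBX (DMSO, 70 °C) would remove the C1 and C2 hydrogens of both ketones and give one indene enone, the hexamethyl ether of caraphenol C F4, in which C3 is the only stereocentre. Hydrogenation (H2, palladium on carbon, EtOAc) should then add both hydrogens syn, from the face opposite the C3 aryl group, and give all-cis 15.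

**Step 4.** The aryllithium may quench itself by intramolecular proton transfer from the allylic, benzylic CH2 group before it adds to the hindered nitrile. The fallback sets out from 6 and comes back at 10, with no carbanion in play. Carbonylative Suzuki–Miyaura coupling of 6 with 3,5-dimethoxyphenylboronic acid (Pd(OAc)2, di(1-adamantyl)-n-butylphosphine, CO, K2CO3, toluene, 100 °C) would give the diaryl ketone F5, and condensation of F5 with hydrazine (AcOH, n-BuOH, 110 °C) would give 10.

**Step 9.** The acidic demethylation may enolise the ketone at C1 and turn the aroyl group to the trans side. The fallback sets out from 15 and comes back at 16; it moves the creation of C1 and C2 to the last, neutral step. Ketone 15 would be dehydrogenated with IBX to the indene enone F4 described above, which has no enolisable stereocentre. BBr3 would then give caraphenol C F6, and hydrogenation (H2, palladium on carbon, MeOH/EtOAc) should add hydrogen opposite the C3 aryl group to give 16.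

## Further compounds

F1 | step 6 | (2R,3R)-3-(3,5-dimethoxyphenyl)-4,6-dimethoxy-1-[(E)-(4-methoxyphenyl)methylidene]-2-(4-methoxyphenyl)-2,3-dihydro-1H-indene (aryl groups at C2 and C3 trans) | COc1ccc(cc1)/C=C1/c2cc(OC)cc(OC)c2[C@@H](c2cc(OC)cc(OC)c2)[C@@H]1c1ccc(OC)cc1
F2 | step 6 | [(2S,3R)-3-(3,5-dimethoxyphenyl)-4,6-dimethoxy-2-(4-methoxyphenyl)-2,3-dihydro-1H-inden-1-yl](4-methoxyphenyl)methanol, C1 and carbinol carbon not defined | OC(c1ccc(OC)cc1)C1c2cc(OC)cc(OC)c2[C@@H](c2cc(OC)cc(OC)c2)[C@@H]1c1ccc(OC)cc1
F3 | step 6 | [(2S,3R)-3-(3,5-dimethoxyphenyl)-4,6-dimethoxy-2-(4-methoxyphenyl)-2,3-dihydro-1H-inden-1-yl](4-methoxyphenyl)methanone, C1 not defined | O=C(c1ccc(OC)cc1)C1c2cc(OC)cc(OC)c2[C@@H](c2cc(OC)cc(OC)c2)[C@@H]1c1ccc(OC)cc1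
F4 | step 6 | caraphenol C hexamethyl ether, [(1S)-1-(3,5-dimethoxyphenyl)-5,7-dimethoxy-2-(4-methoxyphenyl)-1H-inden-3-yl](4-methoxyphenyl)methanone | O=C(c1ccc(OC)cc1)C1=C(c2ccc(OC)cc2)[C@H](c2cc(OC)cc(OC)c2)c2c(OC)cc(OC)cc21
F5 | step 4 | {2-[(1E)-1,3-bis(4-methoxyphenyl)prop-1-en-2-yl]-4,6-dimethoxyphenyl}(3,5-dimethoxyphenyl)methanone | O=C(c1cc(OC)cc(OC)c1)c1c(OC)cc(OC)cc1/C(Cc1ccc(OC)cc1)=C/c1ccc(OC)cc1
F6 | step 9 | caraphenol C, [(1S)-1-(3,5-dihydroxyphenyl)-5,7-dihydroxy-2-(4-hydroxyphenyl)-1H-inden-3-yl](4-hydroxyphenyl)methanone | O=C(c1ccc(O)cc1)C1=C(c2ccc(O)cc2)[C@H](c2cc(O)cc(O)c2)c2c(O)cc(O)cc21
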